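**Retrosynthetic overview**

1. Ring labels: A and C are the benzene and pyran rings of the 8-prenylchromene half; B and D are the benzene and pyran rings of the 8-hydroxychromene half (chromene numbering O1, C2, C3, C4, C4a, C5 to C8, C8a).
2. Enabling feature: on ring B the free hydroxyl at C8 sits ortho to the pyran oxygen O1 (on C8a), and ring D carries the C3=C4 alkene and the C2 gem-dimethyl group. Rings B/D are therefore the closed, aromatic isomer of a 3-prenyl-1,2-benzoquinone; opening O1–C2 (retro-oxa-6π), undoing the tautomerism and removing the C8 oxygen leads back to the plain 2-prenylphenol 10.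
3. Phenol 10 is cut at the biaryl bond (Suzuki–Miyaura) into boronate 9 and bromophenol 3; 9 comes from bromochromene 8, whose ring C is the Claisen/oxa-6π product of propargyl ether 5, itself made from 3.
4. Both aryl halves thus come from one compound, 4-bromo-2-prenylphenol 3 (4-bromophenol plus prenyl bromide).
5. Order of ring formation: ring C (step 3), biaryl bond (step 5), ring D last (step 6); no protecting group is used.

Key step: step 6

Remark: the target has no stereocenter; the exocyclic double bond of the ortho-quinone methides 7 and 12 is written in the Z geometry that can cyclize, the E isomer of 12 being expected to equilibrate through the same base-mediated tautomerism.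

**Route**

Step 1
Reactants: 1 4-bromophenol; 2 1-bromo-3-methylbut-2-ene (prenyl bromide)
Product: 3 4-bromo-2-(3-methylbut-2-en-1-yl)phenol
Conditions: NaH (1.0 equiv), toluene, 0 °C to rt
Reagents that add atoms: none
Why: In a non-polar solvent the tightly ion-paired sodium phenoxide should be alkylated at carbon through a sodium-bridged cyclic transition state (ortho-C-alkylation of a phenoxide), and the para bromine leaves only the two equivalent ortho carbons open.

Step 2
Reactants: 3 4-bromo-2-(3-methylbut-2-en-1-yl)phenol; 4 3-chloro-3-methylbut-1-yne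
Product: 5 4-bromo-2-(3-methylbut-2-en-1-yl)-1-[(2-methylbut-3-yn-2-yl)oxy]benzene
Conditions: K2CO3 (2 equiv), KI (cat.), CuI (cat.), acetone, 56 °C
Reagents that add atoms: none
Why: Copper-assisted O-alkylation of a phenoxide with a tertiary propargylic chloride (substitution through a copper acetylide) is the standard entry to aryl 1,1-dimethylpropargyl ethers and should leave the aryl bromide and the prenyl group untouched.

Step 3
Reactants: 5 4-bromo-2-(3-methylbut-2-en-1-yl)-1-[(2-methylbut-3-yn-2-yl)oxy]benzene
Product: 8 6-bromo-2,2-dimethyl-8-(3-methylbut-2-en-1-yl)-2H-chromene, via allenylphenol 6 (not isolated), via ortho-quinone methide 7 (not isolated)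
Conditions: PhNEt2, 185 °C
Reagents that add atoms: none
Why: An aromatic propargyl Claisen rearrangement to the only free ortho carbon should give allenylphenol 6 after enolization, and its 1,5-hydrogen shift to ortho-quinone methide 7 followed by oxa-6π electrocyclization is the classical thermal route from aryl propargyl ethers to 2,2-dimethyl-2H-chromenes.

Step 4
Reactants: 8 6-bromo-2,2-dimethyl-8-(3-methylbut-2-en-1-yl)-2H-chromene
Product: 9 2-[2,2-dimethyl-8-(3-methylbut-2-en-1-yl)-2H-chromen-6-yl]-4,4,5,5-tetramethyl-1,3,2-dioxaborolane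
Conditions: B2pin2 (1.1 equiv), Pd(dppf)Cl2 (3 mol%), KOAc (3 equiv), 1,4-dioxane, 90 °C
Reagents that add atoms: bis(pinacolato)diboron, CC1(C)OB(OC1(C)C)B1OC(C)(C)C(C)(C)O1
Why: Miyaura borylation (oxidative addition of the aryl bromide to zerovalent palladium, acetate-assisted transmetalation, reductive elimination) is reliable for electron-rich aryl bromides and tolerates trisubstituted and styrenyl alkenes.

Step 5
Reactants: 9 2-[2,2-dimethyl-8-(3-methylbut-2-en-1-yl)-2H-chromen-6-yl]-4,4,5,5-tetramethyl-1,3,2-dioxaborolane; 3 4-bromo-2-(3-methylbut-2-en-1-yl)phenol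
Product: 10 4-[2,2-dimethyl-8-(3-methylbut-2-en-1-yl)-2H-chromen-6-yl]-2-(3-methylbut-2-en-1-yl)phenol
Conditions: Pd(dppf)Cl2 (5 mol%), K2CO3 (3 equiv), 1,4-dioxane/H2O (4:1), 85 °C
Reagents that add atoms: none
Why: Suzuki–Miyaura coupling should form the biaryl bond readily because neither carbon has an ortho substituent, and the free phenol is tolerated as its phenoxide in aqueous carbonate.

Step 6
Reactants: 10 4-[2,2-dimethyl-8-(3-methylbut-2-en-1-yl)-2H-chromen-6-yl]-2-(3-methylbut-2-en-1-yl)phenol
Product: 13 6-[2,2-dimethyl-8-(3-methylbut-2-en-1-yl)-2H-chromen-6-yl]-2,2-dimethyl-2H-chromen-8-ol, via ortho-quinone 11 (not isolated), via hydroxy ortho-quinone methide 12 (not isolated)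
Conditions: (KSO3)2NO (2.0 equiv), aq. KH2PO4 (pH 6), Aliquat 336 (cat.), CH2Cl2, 0 °C, until the violet colour of the reagent fades; aqueous layer drawn off; then Et3N (0.3 equiv), CH2Cl2, 0 °C to rt, Ar
Reagents that add atoms: Fremy's salt (dipotassium nitrosodisulfonate), [K+].[K+].[O]N(S(=O)(=O)[O-])S(=O)(=O)[O-] (supplies the C8 oxygen)
Why: Proposed new method: (KSO3)2NO should turn the 2,4-disubstituted phenol into ortho-quinone 11 by Teuber oxidation (phenoxyl radical, capture of a second nitroxyl radical at the only hydrogen-bearing ortho carbon, loss of imidodisulfonate), after which Et3N removes a proton from the benzylic and allylic CH2 of the prenyl group and the extended dienolate is protonated on the new, remote carbonyl oxygen to give hydroxy ortho-quinone methide 12, whose O=C–C=CH–CH=CMe2 unit closes by a thermal disrotatory oxa-6π electrocyclization that joins the former phenol oxygen to the CMe2 carbon and restores the aromatic ring. The closest known reaction types are the Teuber oxidation of para-substituted phenols to ortho-quinones and the amine-mediated isomerization of 2-prenyl-1,4-benzoquinones to 2,2-dimethyl-2H-chromen-6-ols; the ortho-quinone version and its telescoping from the phenol are new. Ring D is closed by this 6π electrocyclization of a 1-oxatriene (formally a 6-endo closure), and no stereocenter arises because C2 carries two methyl groups. The step needs site selectivity in the oxygenation, which the substitution of ring B secures (aryl at the para carbon, prenyl at one ortho carbon, one free ortho carbon), and selectivity between the two oxygens in the closure, which is secured because only the original phenol oxygen remains a carbonyl conjugated to the exocyclic diene while the new oxygen becomes the C8 hydroxyl. The oxidant is removed before the base is added because the product phenol has a free para position and would otherwise be oxidized further.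

**Compound list**

1 | 4-bromophenol | Oc1ccc(Br)cc1 | starting material
2 | 1-bromo-3-methylbut-2-ene (prenyl bromide) | CC(C)=CCBr | starting material
3 | 4-bromo-2-(3-methylbut-2-en-1-yl)phenol | CC(C)=CCc1cc(Br)ccc1O | intermediate
4 | 3-chloro-3-methylbut-1-yne | C#CC(C)(C)Cl | starting material
5 | 4-bromo-2-(3-methylbut-2-en-1-yl)-1-[(2-methylbut-3-yn-2-yl)oxy]benzene | CC(C)=CCc1cc(Br)ccc1OC(C)(C)C#C | intermediate
6 | 4-bromo-2-(3-methylbuta-1,2-dien-1-yl)-6-(3-methylbut-2-en-1-yl)phenol | CC(C)=CCc1cc(Br)cc(C=C=C(C)C)c1O | intermediate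
7 | (6Z)-4-bromo-6-(3-methylbut-2-en-1-ylidene)-2-(3-methylbut-2-en-1-yl)cyclohexa-2,4-dien-1-one | O=C1C(CC=C(C)C)=CC(Br)=C/C1=C/C=C(C)C | intermediate
8 | 6-bromo-2,2-dimethyl-8-(3-methylbut-2-en-1-yl)-2H-chromene | CC(C)=CCc1cc(Br)cc2c1OC(C)(C)C=C2 | intermediate
9 | 2-[2,2-dimethyl-8-(3-methylbut-2-en-1-yl)-2H-chromen-6-yl]-4,4,5,5-tetramethyl-1,3,2-dioxaborolane | CC(C)=CCc1cc(B3OC(C)(C)C(C)(C)O3)cc2c1OC(C)(C)C=C2 | intermediate
10 | 4-[2,2-dimethyl-8-(3-methylbut-2-en-1-yl)-2H-chromen-6-yl]-2-(3-methylbut-2-en-1-yl)phenol | CC(C)=CCc1cc(-c2ccc(O)c(CC=C(C)C)c2)cc2c1OC(C)(C)C=C2 | intermediate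
11 | 5-[2,2-dimethyl-8-(3-methylbut-2-en-1-yl)-2H-chromen-6-yl]-3-(3-methylbut-2-en-1-yl)cyclohexa-3,5-diene-1,2-dione | O=C1C(=O)C=C(c2cc(CC=C(C)C)c3OC(C)(C)C=Cc3c2)C=C1CC=C(C)C | intermediate
12 | (6Z)-4-[2,2-dimethyl-8-(3-methylbut-2-en-1-yl)-2H-chromen-6-yl]-2-hydroxy-6-(3-methylbut-2-en-1-ylidene)cyclohexa-2,4-dien-1-one | O=C1C(O)=CC(c2cc(CC=C(C)C)c3OC(C)(C)C=Cc3c2)=C/C1=C/C=C(C)C | intermediate
13 | 6-[2,2-dimethyl-8-(3-methylbut-2-en-1-yl)-2H-chromen-6-yl]-2,2-dimethyl-2H-chromen-8-ol | CC(C)=CCc1cc(-c2cc(O)c3c(c2)C=CC(C)(C)O3)cc2c1OC(C)(C)C=C2 | target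

**Step count and risks**

Total step count: 6. Longest linear sequence: 6 steps (1 → 3 → 5 → 8 → 9 → 10 → 13); compound 3 enters a second time as the coupling partner in step 5.

Steps most likely to fail:

1. Step 6 (proposed new method). The oxygenation may take the wrong site or run on to over-oxidation, and bimolecular consumption of the ortho-quinone (dimerization, amine addition) may outrun its tautomerization. The fallback brings the C8 oxygen in from the start as a methyl ether and closes ring D before the biaryl coupling, all by known chemistry; it sets out from boronate 9 and returns to the route at 13. Commercial 4-bromo-2-methoxyphenol (COc1cc(Br)ccc1O) would be O-alkylated with 4 (K2CO3, KI, CuI, acetone) to 4-bromo-2-methoxy-1-[(2-methylbut-3-yn-2-yl)oxy]benzene F1. Heating F1 in PhNEt2 should rearrange it (aromatic propargyl Claisen rearrangement, 1,5-hydrogen shift, oxa-6π electrocyclization) to 6-bromo-8-methoxy-2,2-dimethyl-2H-chromene F2. Suzuki–Miyaura coupling of F2 with 9 (Pd(dppf)Cl2, K2CO3, aqueous 1,4-dioxane) should give 6-[2,2-dimethyl-8-(3-methylbut-2-en-1-yl)-2H-chromen-6-yl]-8-methoxy-2,2-dimethyl-2H-chromene F3, and nucleophilic O-demethylation with NaSEt in DMF at 130 °C, which spares the acid-sensitive chromenes and the prenyl group, should then give 13.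

2. Step 1. O-alkylation and double alkylation may compete with the wanted ortho-C-alkylation. The fallback replaces direct C-alkylation by a sigmatropic transfer; it sets out from 1 and returns at 3. O-alkylation of 1 with 4 (K2CO3, KI, CuI, acetone) would give 1-bromo-4-[(2-methylbut-3-yn-2-yl)oxy]benzene F4. Semihydrogenation over Lindlar catalyst (Pd on CaCO3 poisoned with Pb(OAc)2, quinoline, H2, rt) would give the 1,1-dimethylallyl ether 1-bromo-4-[(2-methylbut-3-en-2-yl)oxy]benzene F5. Aromatic Claisen rearrangement of F5 (xylene, about 130 °C) transfers the allyl unit with inversion to the ortho carbon and should deliver 3 as the only C-prenylated isomer.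

3. Step 2. O-alkylation of the hindered ortho-substituted phenoxide may be slow, so that elimination of the tertiary chloride takes over. The fallback replaces the ether/Claisen sequence by a direct annulation; it sets out from 3 and returns at 8, leaving out 5. Treatment of 3 with Ti(OEt)4 and 3-methylbut-2-enal in refluxing toluene (metal phenoxide–enal chromenylation: ortho-C-alkylation of the titanium phenoxide, loss of water to the same ortho-quinone methide 7, oxa-6π electrocyclization) should give 8 directly.

**Further compounds**

F1 | step 6 | 4-bromo-2-methoxy-1-[(2-methylbut-3-yn-2-yl)oxy]benzene | COc1cc(Br)ccc1OC(C)(C)C#C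
F2 | step 6 | 6-bromo-8-methoxy-2,2-dimethyl-2H-chromene | COc1cc(Br)cc2c1OC(C)(C)C=C2
F3 | step 6 | 6-[2,2-dimethyl-8-(3-methylbut-2-en-1-yl)-2H-chromen-6-yl]-8-methoxy-2,2-dimethyl-2H-chromene | COc1cc(-c2cc(CC=C(C)C)c3OC(C)(C)C=Cc3c2)cc2c1OC(C)(C)C=C2
F4 | step 1 | 1-bromo-4-[(2-methylbut-3-yn-2-yl)oxy]benzene | C#CC(C)(C)Oc1ccc(Br)cc1
F5 | step 1 | 1-bromo-4-[(2-methylbut-3-en-2-yl)oxy]benzene | C=CC(C)(C)Oc1ccc(Br)cc1
F0 | step 2 | none | none
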